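The numbers of this flask are made up; the flask was simulated.

The catalyst leaves step 2 as it entered, so [catalyst] stays at its charge, and steps 2 and 5 both run on the same product [substrate][dissolved gas].

substrate 0.066 M; gas phase 31 mM (held); catalyst 1.8 mM; time 4.0 d

    gas phase ⇌ dissolved gas, rate k1*(csat - [dissolved gas]) (k1 = 0.0045 min⁻¹, csat = 31 mM)
    substrate + dissolved gas + catalyst → catalyst + target (k2 = 5.0 M⁻² min⁻¹)
    substrate ⇌ dormant form (K3 = 14, k3 = 0.0017 min⁻¹)
    crystals ⇌ target, rate k4*(cs4 - [target]) while solid is left; crystals form when [target] > cs4 (cs4 = 45 mM, k4 = 0.0096 min⁻¹)
    substrate + dissolved gas → uncatalysed product (k5 = 0.014 M⁻¹ min⁻¹)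

- for target the crystals are counted in
- as a solid, counted per litre of solution: crystals
- at the start none of the gas is dissolved
- run time (flask): 4.0 d

* amount of target and crystals together at 4.0 d, in percent of the substrate charged
* concentration of dissolved gas in solution at 4.0 d, in percent of saturation

The ratio of these two rates therefore holds at every moment, however the crossing of the gas and the dormant form shift that product. We carry one quantity, the target share, a selectivity: the fraction of consumed substrate that becomes target, k2[catalyst]/(k2[catalyst] + k5), here 39.1%. In this flask the share is under 0.5 because the uncatalysed route is faster than the catalysed one.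

So y is this share times the fraction of the charge consumed, and in this flask target can reach at most 25.8 mM, less than the solubility of 45 mM, so no crystals form. Our reckoning stops there: we give no figure of our own for the fraction consumed, for y or for the gas.

The forecast gives 12.8% (range 12% to 13.6%) and 98.9% (range 98.6% to 99.2%), on the ground that “Substrate drains quickly into the dormant form”.

The flask gives 12.8% and 98.9%, inside both ranges. A flask charged with 2.69 mM of catalyst has y moved by 5 points, while the forecast's range spans 1.6 percentage points. Divided by the target share, 12.8% means 32.7% of the charge consumed by 4.0 d. For a neighbour flask, like this one but charged with 0.0072 M of catalyst, the same expression gives a target share of 72.0%, and that neighbour ends with 35.3% target beside 13.7% uncatalysed product, a share of 72.0%.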